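**Retrosynthetic overview**
1. Target 18 ← non-basic global deprotection of the protected (3S)-isoflavanone 16 ← oxidation of cis-(3S,4S)-isoflavan-4-ol 15 ← Ru transfer-hydrogenation cascade with dynamic kinetic resolution on isoflavone 13 (C3 is set here, stereoconvergently) ← Stille prenylation of bromide 12.
2. Key disconnection: C3 and its aryl ring are excised from the pyranone ring of 12. The six-membered ring O1–C2–C3–C4–C4a–C8a is made from the five-membered furan ring (O1–C2–C3–C3a–C7a) of 3-silyloxybenzofuran 2 by inserting aryl(chloro)carbene 9 (from diazirine 8) into the C2=C3 bond.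
3. Enabling feature: in the target, C3 sits between C2 (bound to ring oxygen O1) and the C4 carbonyl. Removing it leaves the enol ether O1–C2=C3(OSi), a π bond carrying two oxygen donors that captures the carbene and then expels chloride. Only the C2–C3 bond lies in the cyclopropane, so the aryl carbon can only end between C2 and the carbonyl carbon.
4. Ring order: A ring and furanone ring are bought (1) → temporary cyclopropane (bicyclo[3.1.0] unit, not in the target) → its zero bridge is cleaved to give ring C (step 6). The B ring is bought as nitrile 3, whose nitrile carbon becomes C3.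
5. The prenyl alkene is kept out until after the carbene step (Br as placeholder). Silicon serves as enol activator, A-ring protection and chloride sink.

Key step: step 6

Remark: the target stereocentre is read as 3S (C4 > C2 > C1′ > H); the (S,S) Ru catalyst in step 8 is assigned by analogy with the known sense of reduction of 4-chromanone and would be exchanged for its antipode if the first run showed the opposite sense.

**Step 1**
Reactants: 1 4,6-dihydroxybenzofuran-3(2H)-one
Product: 2 3,4,6-tris(tert-butyldimethylsilyloxy)benzofuran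
Conditions: TBSOTf (3.4 equiv), Et3N (4.5 equiv), CH2Cl2, 0 °C to rt; non-aqueous work-up (pentane, filtration)
Reagents that add atoms: tert-butyldimethylsilyl trifluoromethanesulfonate CC(C)(C)[Si](C)(C)OS(=O)(=O)C(F)(F)F
Why: Silyl triflate/amine O-silylation of both phenols and soft enolisation of the furanone (driven by aromatisation to the benzofuran) should give the silyl enol ether, whose C2=C3 bond is the only non-arene π bond.

**Step 2**
Reactants: 3 4-hydroxy-2-methoxybenzonitrile
Product: 4 5-bromo-4-hydroxy-2-methoxybenzonitrile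
Conditions: NBS (1.0 equiv), MeCN, 0 °C
Reagents that add atoms: N-bromosuccinimide BrN1C(=O)CCC1=O
Why: Electrophilic aromatic bromination should go to C5, which is ortho to OH and para to OMe, rather than to the hindered C3 between the two oxygens.

**Step 3**
Reactants: 4 5-bromo-4-hydroxy-2-methoxybenzonitrile
Product: 5 5-bromo-2-methoxy-4-(methoxymethoxy)benzonitrile
Conditions: MOMCl, i-Pr2NEt, CH2Cl2, 0 °C to rt
Reagents that add atoms: chloromethyl methyl ether COCCl
Why: O-alkylation of the acidic phenol gives a MOM acetal, chosen because it is inert to amide base, aqueous hypochlorite, carbenes, Pd(0) and Ru–H, where an aryl silyl ether of this acidic phenol would be cleaved.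

**Step 4**
Reactants: 5 5-bromo-2-methoxy-4-(methoxymethoxy)benzonitrile
Product: 7 5-bromo-2-methoxy-4-(methoxymethoxy)benzamidine, via lithium N,N'-bis(trimethylsilyl)amidinate 6 (not isolated)
Conditions: LiHMDS (1.5 equiv), THF, 0 °C to rt; then MeOH, 0 °C
Reagents that add atoms: lithium bis(trimethylsilyl)amide [Li+].C[Si](C)(C)[N-][Si](C)(C)C
Why: Addition of the silylamide to the nitrile followed by methanolysis of the N–Si bonds is the standard amidine synthesis, and the acid-free quench keeps the MOM ether.

**Step 5**
Reactants: 7 5-bromo-2-methoxy-4-(methoxymethoxy)benzamidine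
Product: 8 3-[5-bromo-2-methoxy-4-(methoxymethoxy)phenyl]-3-chloro-3H-diazirine
Conditions: aq. NaOCl (2.2 equiv), LiCl, DMSO/pentane, 0 °C to rt; kept cold in the dark and used at once as a pentane solution
Reagents that add atoms: sodium hypochlorite [Na+].[O-]Cl
Why: Graham oxidation of an amidine (N-chlorination, ring closure, chloride transfer to carbon) should give the aryl chlorodiazirine, with the meta bromine tempering the lability caused by the two alkoxy groups.

**Step 6**
Reactants: 2 3,4,6-tris(tert-butyldimethylsilyloxy)benzofuran; 8 3-[5-bromo-2-methoxy-4-(methoxymethoxy)phenyl]-3-chloro-3H-diazirine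
Product: 12 3-[5-bromo-2-methoxy-4-(methoxymethoxy)phenyl]-5,7-bis(tert-butyldimethylsilyloxy)-4H-chromen-4-one, via aryl(chloro)carbene 9 (not isolated), via chlorocyclopropane-fused benzofuran 10 (not isolated), via 4-silyloxychromenylium chloride 11 (not isolated)
Conditions: 2 (1.5 equiv), Na2CO3 (solid), PhMe/MeCN, 50–60 °C, dark, slow addition of 8; then aq. NaHCO3
Reagents that add atoms: none
Why: Thermolysis of 8 extrudes N2 to give singlet aryl(chloro)carbene 9, which adds in a concerted [2+1] fashion to the C2=C3 enol ether bond of 2 (the most nucleophilic π bond, raised by O1 and the 3-silyloxy group) to give cyclopropa[b]benzofuran 10. In 10 the lone pair on O1 and the 6b-silyloxy group drive a disrotatory 2π-electrocyclic opening in which chloride leaves and the ring-fusion bond (the old C2–C3 bond) breaks, so the five-membered furan ring becomes the six-membered pyrylium ring of 11 with the carbene carbon as C3, after which chloride takes the silyl group from O4 and releases chromone 12 and TBSCl. The closest known reactions are the dihalocarbene ring expansion of cyclic silyl enol ethers to 2-halo-enones and the chlorodiazirine carbon-atom insertion into indoles and pyrroles (Ciamician–Dennstedt type). The only ring closed is the three-membered ring, by a concerted cheletropic [2+1] addition, and the pyranone ring is not closed by a cyclisation but arises by cleavage of the zero-atom bridge of the bicyclo[3.1.0] unit. No stereocentre survives the step (C3 is sp2 in 12 and is set in step 8), and both cyclopropane diastereomers should converge, the one with chloride syn to the furan ring opening in concert and the other expected to ionise first to the aryl-stabilised cyclopropyl cation. The selectivities needed are attack at the enol ether rather than at an arene, secured by the doubly donor-substituted C2=C3 bond and by keeping the prenyl alkene out until step 7, and the regiochemistry of insertion, which is built in because only the C2–C3 bond belongs to the cyclopropane, so migration of the electron-rich A ring cannot compete.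

**Step 7**
Reactants: 12 3-[5-bromo-2-methoxy-4-(methoxymethoxy)phenyl]-5,7-bis(tert-butyldimethylsilyloxy)-4H-chromen-4-one
Product: 13 5,7-bis(tert-butyldimethylsilyloxy)-3-[2-methoxy-4-(methoxymethoxy)-5-(3-methylbut-2-en-1-yl)phenyl]-4H-chromen-4-one
Conditions: tributyl(3-methylbut-2-en-1-yl)stannane (1.5 equiv), Pd(PPh3)4 (5 mol %), PhMe, 100 °C
Reagents that add atoms: tributyl(3-methylbut-2-en-1-yl)stannane CCCC[Sn](CCCC)(CCCC)CC=C(C)C
Why: Stille coupling of the aryl bromide with the prenylstannane should transfer the allyl unit through its α-carbon to give the linear prenyl group, and it is run at the achiral, base-stable isoflavone stage.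

**Step 8**
Reactants: 13 5,7-bis(tert-butyldimethylsilyloxy)-3-[2-methoxy-4-(methoxymethoxy)-5-(3-methylbut-2-en-1-yl)phenyl]-4H-chromen-4-one
Product: 15 (3S,4S)-5,7-bis(tert-butyldimethylsilyloxy)-3-[2-methoxy-4-(methoxymethoxy)-5-(3-methylbut-2-en-1-yl)phenyl]chroman-4-ol, via racemic isoflavanone 14 (not isolated)
Conditions: RuCl[(S,S)-TsDPEN](p-cymene) (5 mol %), HCO2H/Et3N (1:1), EtOAc, 40 °C
Reagents that add atoms: none
Why: This is a Noyori–Ikariya asymmetric transfer hydrogenation run as a cascade in which Ru–H first reduces the chromone C2=C3 bond to 14, whose C3–H epimerises rapidly through the enol under Et3N, and the (S,S) catalyst then reduces the C4 carbonyl of the 3S ketone selectively with hydride delivered anti to the 3-aryl group (dynamic kinetic resolution), so the catalyst sets C4 as S, the cis relationship sets C3 as S, and the racemic intermediate is funnelled into one isomer while the isolated prenyl alkene is left alone.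

**Step 9**
Reactants: 15 (3S,4S)-5,7-bis(tert-butyldimethylsilyloxy)-3-[2-methoxy-4-(methoxymethoxy)-5-(3-methylbut-2-en-1-yl)phenyl]chroman-4-ol
Product: 16 (3S)-5,7-bis(tert-butyldimethylsilyloxy)-3-[2-methoxy-4-(methoxymethoxy)-5-(3-methylbut-2-en-1-yl)phenyl]chroman-4-one
Conditions: Dess–Martin periodinane, NaHCO3, CH2Cl2, 0 °C; cold neutral work-up
Reagents that add atoms: none
Why: Dess–Martin oxidation of the benzylic alcohol under bicarbonate buffering removes the auxiliary C4 stereocentre and should leave the α-aryl C3–H untouched, because no base able to enolise the new ketone is present.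

**Step 10**
Reactants: 16 (3S)-5,7-bis(tert-butyldimethylsilyloxy)-3-[2-methoxy-4-(methoxymethoxy)-5-(3-methylbut-2-en-1-yl)phenyl]chroman-4-one
Product: 18 (3S)-5,7-dihydroxy-3-[4-hydroxy-2-methoxy-5-(3-methylbut-2-en-1-yl)phenyl]chroman-4-one, via 4'-phenol bis(silyl) ether 17 (not isolated)
Conditions: ZnBr2 (1.5 equiv), n-PrSH (3 equiv), CH2Cl2, 0 °C, 10 min; then HF·pyridine, pyridine, THF, 0 °C to rt
Reagents that add atoms: none
Why: Lewis acid–thiol cleavage of the aryl MOM acetal followed by pyridine-buffered fluoride desilylation is a non-basic two-stage global deprotection, chosen because base would epimerise C3 through the enolate and a strong protic acid would cyclise the prenyl group onto the 4′-OH.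

**Compound list**
1 | 4,6-dihydroxybenzofuran-3(2H)-one | O=C1COc2cc(O)cc(O)c12 | starting material
2 | 3,4,6-tris(tert-butyldimethylsilyloxy)benzofuran | CC(C)(C)[Si](C)(C)Oc1coc2cc(O[Si](C)(C)C(C)(C)C)cc(O[Si](C)(C)C(C)(C)C)c12 | intermediate
3 | 4-hydroxy-2-methoxybenzonitrile | N#Cc1ccc(O)cc1OC | starting material
4 | 5-bromo-4-hydroxy-2-methoxybenzonitrile | N#Cc1cc(Br)c(O)cc1OC | intermediate
5 | 5-bromo-2-methoxy-4-(methoxymethoxy)benzonitrile | N#Cc1cc(Br)c(OCOC)cc1OC | intermediate
6 | lithium N,N'-bis(trimethylsilyl)-5-bromo-2-methoxy-4-(methoxymethoxy)benzamidinate | [Li+].C[Si](C)(C)N=C([N-][Si](C)(C)C)c1cc(Br)c(OCOC)cc1OC | intermediate (not isolated)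
7 | 5-bromo-2-methoxy-4-(methoxymethoxy)benzamidine | NC(=N)c1cc(Br)c(OCOC)cc1OC | intermediate
8 | 3-[5-bromo-2-methoxy-4-(methoxymethoxy)phenyl]-3-chloro-3H-diazirine | ClC1(N=N1)c1cc(Br)c(OCOC)cc1OC | intermediate
9 | [5-bromo-2-methoxy-4-(methoxymethoxy)phenyl](chloro)carbene | Cl[C]c1cc(Br)c(OCOC)cc1OC | intermediate (not isolated)
10 | 1-[5-bromo-2-methoxy-4-(methoxymethoxy)phenyl]-1-chloro-4,6,6b-tris(tert-butyldimethylsilyloxy)-1a,6b-dihydro-1H-cyclopropa[b]benzofuran (diastereomer mixture) | ClC1(c2cc(Br)c(OCOC)cc2OC)C2Oc3cc(O[Si](C)(C)C(C)(C)C)cc(O[Si](C)(C)C(C)(C)C)c3C12O[Si](C)(C)C(C)(C)C | intermediate (not isolated)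
11 | 3-[5-bromo-2-methoxy-4-(methoxymethoxy)phenyl]-4,5,7-tris(tert-butyldimethylsilyloxy)chromenylium chloride | CC(C)(C)[Si](C)(C)Oc1c(-c2cc(Br)c(OCOC)cc2OC)c[o+]c2cc(O[Si](C)(C)C(C)(C)C)cc(O[Si](C)(C)C(C)(C)C)c12.[Cl-] | intermediate (not isolated)
12 | 3-[5-bromo-2-methoxy-4-(methoxymethoxy)phenyl]-5,7-bis(tert-butyldimethylsilyloxy)-4H-chromen-4-one | O=c1c(-c2cc(Br)c(OCOC)cc2OC)coc2cc(O[Si](C)(C)C(C)(C)C)cc(O[Si](C)(C)C(C)(C)C)c12 | intermediate
13 | 5,7-bis(tert-butyldimethylsilyloxy)-3-[2-methoxy-4-(methoxymethoxy)-5-(3-methylbut-2-en-1-yl)phenyl]-4H-chromen-4-one | O=c1c(-c2cc(CC=C(C)C)c(OCOC)cc2OC)coc2cc(O[Si](C)(C)C(C)(C)C)cc(O[Si](C)(C)C(C)(C)C)c12 | intermediate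
14 | rac-5,7-bis(tert-butyldimethylsilyloxy)-3-[2-methoxy-4-(methoxymethoxy)-5-(3-methylbut-2-en-1-yl)phenyl]chroman-4-one | O=C1C(c2cc(CC=C(C)C)c(OCOC)cc2OC)COc2cc(O[Si](C)(C)C(C)(C)C)cc(O[Si](C)(C)C(C)(C)C)c12 | intermediate (not isolated)
15 | (3S,4S)-5,7-bis(tert-butyldimethylsilyloxy)-3-[2-methoxy-4-(methoxymethoxy)-5-(3-methylbut-2-en-1-yl)phenyl]chroman-4-ol | COc1cc(OCOC)c(CC=C(C)C)cc1[C@H]1COc2cc(O[Si](C)(C)C(C)(C)C)cc(O[Si](C)(C)C(C)(C)C)c2[C@H]1O | intermediate
16 | (3S)-5,7-bis(tert-butyldimethylsilyloxy)-3-[2-methoxy-4-(methoxymethoxy)-5-(3-methylbut-2-en-1-yl)phenyl]chroman-4-one | COc1cc(OCOC)c(CC=C(C)C)cc1[C@H]1COc2cc(O[Si](C)(C)C(C)(C)C)cc(O[Si](C)(C)C(C)(C)C)c2C1=O | intermediate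
17 | (3S)-5,7-bis(tert-butyldimethylsilyloxy)-3-[4-hydroxy-2-methoxy-5-(3-methylbut-2-en-1-yl)phenyl]chroman-4-one | COc1cc(O)c(CC=C(C)C)cc1[C@H]1COc2cc(O[Si](C)(C)C(C)(C)C)cc(O[Si](C)(C)C(C)(C)C)c2C1=O | intermediate (not isolated)
18 | (3S)-5,7-dihydroxy-3-[4-hydroxy-2-methoxy-5-(3-methylbut-2-en-1-yl)phenyl]chroman-4-one | COc1cc(O)c(CC=C(C)C)cc1[C@H]1COc2cc(O)cc(O)c2C1=O | target

**Step count and risks**
Total step count: 10. Longest linear sequence: 9 steps (3 → 4 → 5 → 7 → 8 → 12 → 13 → 15 → 16 → 18).

Steps most likely to fail: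

Step 6. The electron-rich diazirine may decompose or ionise faster than the carbene is captured by the enol ether, the enol ether may be desilylated by adventitious acid, or the cyclopropane diastereomer with exo chloride may open too slowly. The fallback sets out from 2 and also bypasses diazirine 8. Treatment of 2 with dibromocarbene (CHBr3, KOtBu, pentane, −20 °C, then warming) is the classical dihalocarbene ring expansion of a silyl enol ether and should give 3-bromo-5,7-bis(tert-butyldimethylsilyloxy)-4H-chromen-4-one F1, so the five-to-six ring expansion is kept. The B ring is then attached by cross-coupling: commercial 2-bromo-5-methoxyphenol is iodinated para to OH (NIS, MeCN) to 2-bromo-4-iodo-5-methoxyphenol F2 and protected (MOMCl, i-Pr2NEt) as 1-bromo-5-iodo-4-methoxy-2-(methoxymethoxy)benzene F3. Selective iodine–magnesium exchange (i-PrMgCl·LiCl, −20 °C) and transmetalation with ZnCl2 give [5-bromo-2-methoxy-4-(methoxymethoxy)phenyl]zinc chloride F4, and Negishi coupling with F1 (Pd(PPh3)4, THF, rt; the activated vinylic C–Br should react before the aryl C–Br) returns to the route at 12.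

Step 8. Hydride transfer to the C4 carbonyl may be too slow because it is flanked by the peri 5-silyloxy group and deactivated by two oxygen donors, or the cascade may stall so that resolution is incomplete. The fallback sets out from 13 and sets C3 by enantioselective protonation instead of carbonyl reduction. 1,4-Reduction with L-Selectride (THF, −78 °C) and trapping of the enolate with allyl chloroformate should give allyl 5,7-bis(tert-butyldimethylsilyloxy)-3-[2-methoxy-4-(methoxymethoxy)-5-(3-methylbut-2-en-1-yl)phenyl]-2H-chromen-4-yl carbonate F5. Pd-catalysed decarboxylative asymmetric protonation (Pd2(dba)3, a (CF3)3-t-BuPHOX ligand, Meldrum's acid, dioxane, 40 °C), a method established for tertiary α-aryl chromanones, should then deliver the ketone directly; the ligand antipode that gives the 3S ketone is assigned in a pilot run. The fallback returns to the route at 16, so step 9 is not needed.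

Step 10. Lewis-acid-promoted enolisation during MOM cleavage may erode the configuration at C3, or the prenyl group may cyclise onto the liberated 4′-phenol. The fallback sets out from 13 and moves the acetal cleavage to the achiral isoflavone stage. ZnBr2/n-PrSH (CH2Cl2, 0 °C) should give 5,7-bis(tert-butyldimethylsilyloxy)-3-[4-hydroxy-2-methoxy-5-(3-methylbut-2-en-1-yl)phenyl]-4H-chromen-4-one F6; any loss of an A-ring silyl group would be repaired with TBSCl/imidazole. The transfer-hydrogenation cascade of step 8, which tolerates a free B-ring phenol, should give (3S,4S)-5,7-bis(tert-butyldimethylsilyloxy)-3-[4-hydroxy-2-methoxy-5-(3-methylbut-2-en-1-yl)phenyl]chroman-4-ol F7. Oxidation of the benzylic alcohol with activated MnO2 (CH2Cl2, rt), which is neutral and spares the phenol, returns to the route at 17, and only the buffered fluoride stage of step 10 remains.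

**Further compounds**
F1 | step 6 | 3-bromo-5,7-bis(tert-butyldimethylsilyloxy)-4H-chromen-4-one | O=c1c(Br)coc2cc(O[Si](C)(C)C(C)(C)C)cc(O[Si](C)(C)C(C)(C)C)c12
F2 | step 6 | 2-bromo-4-iodo-5-methoxyphenol | Oc1cc(OC)c(I)cc1Br
F3 | step 6 | 1-bromo-5-iodo-4-methoxy-2-(methoxymethoxy)benzene | COCOc1cc(OC)c(I)cc1Br
F4 | step 6 | [5-bromo-2-methoxy-4-(methoxymethoxy)phenyl]zinc chloride | COCOc1cc(OC)c([Zn]Cl)cc1Br
F5 | step 8 | allyl 5,7-bis(tert-butyldimethylsilyloxy)-3-[2-methoxy-4-(methoxymethoxy)-5-(3-methylbut-2-en-1-yl)phenyl]-2H-chromen-4-yl carbonate | C=CCOC(=O)OC1=C(c2cc(CC=C(C)C)c(OCOC)cc2OC)COc2cc(O[Si](C)(C)C(C)(C)C)cc(O[Si](C)(C)C(C)(C)C)c12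
F6 | step 10 | 5,7-bis(tert-butyldimethylsilyloxy)-3-[4-hydroxy-2-methoxy-5-(3-methylbut-2-en-1-yl)phenyl]-4H-chromen-4-one | O=c1c(-c2cc(CC=C(C)C)c(O)cc2OC)coc2cc(O[Si](C)(C)C(C)(C)C)cc(O[Si](C)(C)C(C)(C)C)c12
F7 | step 10 | (3S,4S)-5,7-bis(tert-butyldimethylsilyloxy)-3-[4-hydroxy-2-methoxy-5-(3-methylbut-2-en-1-yl)phenyl]chroman-4-ol | COc1cc(O)c(CC=C(C)C)cc1[C@H]1COc2cc(O[Si](C)(C)C(C)(C)C)cc(O[Si](C)(C)C(C)(C)C)c2[C@H]1O
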